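## The problem

The target 21 (CNP0112088.1) is a (2S)-flavanone. Ring A is phloroglucinol-derived (5-OH, 6-prenyl, 7-OMe, C8–H) and is fused through C4a/C8a to the dihydropyranone ring C, which carries a 2-geranyl-3,4-dimethoxyphenyl ring B at C2. C2 is the only stereocentre. It is benzylic and β to the C4 carbonyl through O1, so base opens ring C to the 2'-hydroxychalcone and strong acid can ionise C2–O1; either path racemises it. With no second stereocentre to relay from, C2 has to be set by a catalyst and late. A temporary stereocentre at C4 can be steered by C2 (2,4-cis) but is lost when C4 becomes the ketone. Ring A poses a regiochemical problem: the prenyl group must sit between the 5- and 7-oxygens, so the two oxygens flanking C4a must be distinguished before ring C closes. The three trisubstituted alkenes, all attached through ArCH2–CH= positions, exclude hydrogenation, electrophilic oxidants and strong acid (cation–olefin cyclisation, chroman formation onto an ortho phenol). The enabling feature is that O1–C8a=C4a–C4, with C4 at the aldehyde oxidation level, is the heterodiene of an ortho-quinone methide, while C3–C2 with ring B is a styrene whose 4'-methoxy group is para to the vinyl carbon. These two pieces map onto an inverse-demand [4+2] addition that forms C3–C4 and O1–C2 and sets C2 in one event.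

## Retrosynthesis

**21 back to 18 (functional-group adjustment, no skeletal bond cut).** The 5-OH is uncovered last from MOM ether 20, because the free phenol next to the prenyl group is the most acid-sensitive arrangement and is best tolerated once it is hydrogen-bonded to the C4 ketone. The ketone of 20 is traced to alcohol 19 and then to the benzylic methyl ether 18. Carrying C4 as CH2 would require a benzylic oxidation in the presence of three ArCH2–allyl positions; carrying it as a flavone would defer C2 to an asymmetric reduction. Ether 18 is not simpler in skeleton, but it is the direct cycloadduct at the right oxidation level. The forward steps must solvolyse C4–OMe without touching C2–O1 or the MOM group, oxidise without touching the alkenes, and deprotect without base.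

**18 to 9 and 15 (C3–C4 and O1–C2).** Cutting these two bonds opens ring C into salicylaldehyde 9 and styrene 15, two fragments of similar size. Forward, 9 passes through acetal 16 to the methoxy ortho-quinone methide 17, which adds 15. Against the neighbouring cuts (O1–C2 alone by oxa-Michael closure of a chalcone, or O1–C8a alone by aryl ether formation), this one forms ring C and C2 together under acid, so C2 never meets base. It asks the forward reaction for enantiofacial control by a chiral acid, for the aryl group to end on C2, and for the styrene to react in preference to three trisubstituted alkenes.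

**9 to 7, then to 5 and 6 (aryl–prenyl bond).** The prenyl group of 9 is traced through ortho-dienone 8 to the O-prenyl ether 7, and 7 to phenol 5 and prenyl bromide 6. Electrophilic substitution of 5 would go ortho to the free phenol (the wrong carbon). Directed lithiation between the MOM-oxy and methoxy groups would require masking the aldehyde and would not, by itself, tell the two oxygens ortho to the formyl group apart. The para-Claisen–Cope sequence solves both: the prenyl group arrives para to the oxygen that carried it, and that oxygen is released as the single free phenol needed for ring closure. The forward reaction must favour the Cope shift of 8 over its tautomerisation.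

**5 to 4, 2 and 1 (aryl–CHO bond).** Phenol 5 comes from the symmetric bis-MOM aldehyde 4 by loss of one MOM group. Aldehyde 4 comes from arene 2 through aryllithium 3, and 2 from 5-methoxyresorcinol 1. Because 2 and 4 are symmetric, neither the formylation (at the carbon between the two MOM-oxy groups) nor the mono-deprotection has a regiochemical choice. Vilsmeier-type formylation of 1 would go to the wrong carbon, para to a hydroxyl.

**15 to 14, then to 10 and 11 (vinyl C=C and aryl–geranyl bond).** Styrene 15 is the methylenation product of aldehyde 14. Aldehyde 14 is cut at the aryl–CH2 bond to veratraldehyde 10 and geranyl bromide 11, joined through amino alkoxide 12 and aryllithium 13. The position between the formyl and 3-methoxy groups is the one that a chelating in situ aldehyde protection directs lithium to. Bromination of 10 would go to C6 instead, and a Claisen route would deliver the branched (linalyl-type) chain.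

## Roads not taken

**Alternative 1:** The cut is O1–C8a, closed by aryl fluoride displacement, with the C2–O bond made beforehand on an open-chain enone. Chalcone A2, which carries fluorine on ring A where O1 will stand, would be epoxidised with hydrogen peroxide under poly-D-leucine catalysis (Juliá–Colonna) to the trans (αS,βR)-epoxide A1. Reductive cleavage of the Cα–O bond and displacement of fluoride by the remaining benzylic oxygen would close ring C and give 20.
- Merits: the asymmetric step is established chemistry for chalcones and, being a nucleophilic epoxidation, ignores the three trisubstituted alkenes. In this respect it is safer than the chosen plan, whose asymmetric step is untested.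
- Weak points: both aryl groups of A2 are doubly ortho-substituted, which twists the enone and should slow the polyleucine epoxidation and erode its selectivity. The fluoride displacement must occur on a ring carrying two alkoxy groups and an alkyl group, activated only by the ortho carbonyl, under basic conditions in which the β-hydroxy ketone can undergo retro-aldol cleavage or dehydrate back to A2. A fluorinated ring A cannot be drawn from 1, and the α-oxygen is installed only to be removed.
- Comparison: the chosen plan is shorter, forms ring and stereocentre together and keeps C2 away from base. Against the better precedent of this road it sets a fallback for its key step that uses only known reactions.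

**Alternative 2:** The cut is C4a–C5 inside ring A. Dihydropyranone A4, which carries the 2S aryl group and a prenylated β-keto ester side chain, would be treated with base. The extended enolate attacks the ester through the pyranone α-carbon, methanol is lost, and ring A aromatises to the 5,7-dihydroxyflavanone A3. Selective 7-O-methylation would give 21.
- Merits: the prenyl position is fixed by construction (it sits on the carbon between the two carbonyls that become C5 and C7), and ring A needs no protecting groups. Here it is better than the chosen plan, which spends five steps placing the prenyl group and distinguishing the oxygens.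
- Weak points: C2 must be set early and then survive the strong base of the Claisen step. Both A4 and A3 can open by β-elimination of O1 under such conditions, which racemises C2. A3 still needs a selective methylation, and the linear β-keto ester chain is laborious to build.
- Comparison: the chosen plan sets C2 late and under acid and uses aromatic feedstocks; its price is the longer preparation of 9.

**Alternative 3:** The cut is C4a–C4, C4–C3 and O1–C2 around a carbon monoxide carbon. PdCl2(PPh3)2 with Et2NH under CO would join iodophenol A6 and arylacetylene A7 by carbonylative coupling and 6-endo closure to flavone A5. An enantioselective 1,4-reduction would then give 20.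
- Merits: the assembly is highly convergent, well precedented for flavones, tolerant of crowding and gives a stable achiral intermediate. As a ring-forming reaction it is more reliable than the chosen key step.
- Weak points: the stereocentre is deferred to a conjugate reduction of a vinylogous ester flanked by a hindered aryl group. Hydrogenation catalysts would also reduce the side-chain alkenes or the ketone, and hydride conjugate reductions of flavones with high selectivity are scarce, so the novelty risk is moved and not removed. A6 needs iodine placed between a hydroxyl and a MOM-oxy group (the same differentiation problem as 9 without the help of the carbonyl), A7 needs a homologation of 14, and 5-exo closure to an aurone can compete.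
- Comparison: the chosen plan sets C2 while ring C forms and at the correct oxidation level. Against the robustness of the palladium assembly it sets a shorter end game and a resolution-based fallback.

Key step: step 8

Remark on the chemistry: the absolute sense of induction of the chiral acid on this substrate pair cannot be assigned in advance. Whichever antipode proves to favour 2S is meant. C4 of 19 is left undefined because both epimers converge on 20.

## Route

Step 1
Reactants: 1 5-methoxyresorcinol
Product: 2 1-methoxy-3,5-bis(methoxymethoxy)benzene
Conditions: NaH, MOMCl, DMF, 0 °C → rt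
Reagents that add atoms: chloromethyl methyl ether, COCCl
Why: Double Williamson-type O-alkylation of the two equivalent phenoxides. The MOM groups serve as directing groups for step 2, and one of them becomes the 5-O protecting group.

Step 2
Reactants: 2 1-methoxy-3,5-bis(methoxymethoxy)benzene
Product: 4 4-methoxy-2,6-bis(methoxymethoxy)benzaldehyde, via aryllithium 3 (not isolated)
Conditions: n-BuLi, TMEDA, THF, 0 °C; DMF, 0 °C → rt; aq. NH4Cl
Reagents that add atoms: N,N-dimethylformamide, CN(C)C=O
Why: Directed ortho-metalation. The C–H flanked by two chelating MOM-oxy groups is the preferred lithiation site over those flanked by one MOM-oxy and one methoxy group, and formylation of 3 with DMF gives the symmetric aldehyde.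

Step 3
Reactants: 4 4-methoxy-2,6-bis(methoxymethoxy)benzaldehyde
Product: 5 2-hydroxy-4-methoxy-6-(methoxymethoxy)benzaldehyde
Conditions: HCl (cat.), MeOH, 0 °C → rt, stopped at mono-cleavage
Reagents that add atoms: none
Why: Acid-catalysed acetal methanolysis. The two MOM groups are equivalent, and the first phenol formed locks into a hydrogen bond with the aldehyde, which slows loss of the second group, so the reaction should be stoppable at 5.

Step 4
Reactants: 5 2-hydroxy-4-methoxy-6-(methoxymethoxy)benzaldehyde; 6 prenyl bromide
Product: 7 4-methoxy-2-(methoxymethoxy)-6-[(3-methylbut-2-en-1-yl)oxy]benzaldehyde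
Conditions: K2CO3, DMF, 40 °C
Reagents that add atoms: none
Why: Williamson ether synthesis on the only free phenol. The polar aprotic medium favours O- over C-alkylation of the chelated phenoxide.

Step 5
Reactants: 7 4-methoxy-2-(methoxymethoxy)-6-[(3-methylbut-2-en-1-yl)oxy]benzaldehyde
Product: 9 6-hydroxy-4-methoxy-2-(methoxymethoxy)-3-(3-methylbut-2-en-1-yl)benzaldehyde, via ortho-dienone 8 (not isolated)
Conditions: Eu(fod)3 (10 mol%), NaHCO3, PhCl, 80 °C
Reagents that add atoms: none
Why: Para-Claisen–Cope rearrangement. Eu(fod)3 (fod = 6,6,7,7,8,8,8-heptafluoro-2,2-dimethyloctane-3,5-dionate) chelates the aldehyde and ether oxygens and triggers the [3,3] shift to ortho-dienone 8, whose crowded 1,1-dimethylallyl group undergoes a Cope shift to the para carbon before enolisation. The prenyl group thus lands between the methoxy and MOM-oxy groups and the oxygen that carried it becomes the free phenol; this mirrors the known conversion of 5-O-prenyl flavonoids and 2-prenyloxy aryl ketones into their para-C-prenyl isomers.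

Step 6
Reactants: 10 veratraldehyde; 11 geranyl bromide
Product: 14 2-[(2E)-3,7-dimethylocta-2,6-dien-1-yl]-3,4-dimethoxybenzaldehyde, via lithium amino alkoxide 12 (not isolated), via aryllithium 13 (not isolated)
Conditions: LiN(Me)CH2CH2NMe2, THF, −20 °C; n-BuLi (3 equiv), −20 °C; 11 (excess), −78 °C → rt; aq. NH4Cl
Reagents that add atoms: none
Why: In situ α-amino alkoxide protection and directed ortho-lithiation. The chelating diamine arm and the 3-methoxy group together direct lithium to C2, and SN2 alkylation of 13 at the primary allylic carbon of 11 keeps the E alkene. Aqueous work-up returns the aldehyde.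

Step 7
Reactants: 14 2-[(2E)-3,7-dimethylocta-2,6-dien-1-yl]-3,4-dimethoxybenzaldehyde
Product: 15 1-ethenyl-2-[(2E)-3,7-dimethylocta-2,6-dien-1-yl]-3,4-dimethoxybenzene
Conditions: Ph3PCH3Br, KOtBu, THF, 0 °C → rt
Reagents that add atoms: methyltriphenylphosphonium bromide, C[P+](c1ccccc1)(c1ccccc1)c1ccccc1.[Br-]
Why: Wittig methylenation of an aryl aldehyde. The unstabilised ylide leaves the isolated trisubstituted alkenes untouched.

Step 8
Reactants: 9 6-hydroxy-4-methoxy-2-(methoxymethoxy)-3-(3-methylbut-2-en-1-yl)benzaldehyde; 15 1-ethenyl-2-[(2E)-3,7-dimethylocta-2,6-dien-1-yl]-3,4-dimethoxybenzene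
Product: 18 (2S,4S)-2-{2-[(2E)-3,7-dimethylocta-2,6-dien-1-yl]-3,4-dimethoxyphenyl}-4,7-dimethoxy-5-(methoxymethoxy)-6-(3-methylbut-2-en-1-yl)-3,4-dihydro-2H-chromene, via dimethyl acetal 16 (not isolated), via ortho-quinone methide 17 (not isolated)
Conditions: HC(OMe)3 (3 equiv), 3,3'-bis(2,4,6-triisopropylphenyl)-1,1'-binaphthyl-2,2'-diyl N-(trifluoromethylsulfonyl)phosphoramide (10 mol%, the enantiomer found by trial to give the 2S adduct), CH2Cl2, −40 °C; Et3N quench
Reagents that add atoms: trimethyl orthoformate, COC(OC)OC
Why: Proposed new method: the acid and HC(OMe)3 convert 9 into acetal 16, which loses methanol to the methoxy ortho-quinone methide 17, present under the acid as an oxocarbenium ion hydrogen-bonded through its phenol to the chiral phosphoramide anion. The terminal CH2 of styrene 15 attacks C4 and the phenol oxygen collapses on the developing 4-methoxybenzylic cation, an asynchronous inverse-demand hetero-[4+2] addition in which ring C closes as a six-membered ring by C3–C4 bond formation followed within the ion pair by O1–C2 bond formation. The closest known reactions are the racemic acid-catalysed synthesis of 2,4-cis-4-alkoxyflavans from salicylaldehydes, orthoformates and styrenes, and chiral phosphoric acid or N-triflyl phosphoramide catalysed [4+2] additions of ortho-quinone methides from ortho-hydroxybenzyl alcohols to styrenes; the enantioselective acetal version has not been shown. C2 is set by the chiral counter-anion, which must shield one face of the heterodiene so that the styrene adds in the sense leading to 2S; C4 follows from C2 through the endo-type transition state that places aryl and methoxy cis, and it is erased in step 10. The aryl group ends on C2 because the 4-methoxy group para to the vinyl carbon stabilises the benzylic cation; the same donor makes the styrene far more nucleophilic than the three trisubstituted alkenes, so chemoselectivity rests on it and on the low temperature. Only the phenol next to C8–H is free, the one next to the prenyl group being a MOM ether, so closure can give only the 6-prenyl isomer, and a near-concerted closure by oxygen should outrun capture of the cation by the neighbouring geranyl alkene. Quenching with Et3N before warming guards C2 against re-ionisation of the C2–O1 bond.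

Step 9
Reactants: 18 (2S,4S)-4-methoxyflavan from step 8
Product: 19 (2S)-2-{2-[(2E)-3,7-dimethylocta-2,6-dien-1-yl]-3,4-dimethoxyphenyl}-7-methoxy-5-(methoxymethoxy)-6-(3-methylbut-2-en-1-yl)-3,4-dihydro-2H-chromen-4-ol (mixture of C4 epimers)
Conditions: PPTS (cat.), THF/H2O, rt
Reagents that add atoms: water, O
Why: SN1 solvolysis of a benzylic ether. The C4 cation is stabilised by O1, the 5-oxygen and the 7-oxygen, so it should form under acid too weak to ionise C2–O1 or cleave the MOM ether, and water captures it; C2 is untouched and the C4 configuration is irrelevant.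

Step 10
Reactants: 19 (2S)-flavan-4-ol from step 9
Product: 20 (2S)-2-{2-[(2E)-3,7-dimethylocta-2,6-dien-1-yl]-3,4-dimethoxyphenyl}-7-methoxy-5-(methoxymethoxy)-6-(3-methylbut-2-en-1-yl)-2,3-dihydro-4H-chromen-4-one
Conditions: Dess–Martin periodinane, NaHCO3, CH2Cl2, 0 °C → rt
Reagents that add atoms: none
Why: Dess–Martin oxidation of a secondary benzylic alcohol under buffered, neutral conditions. It spares the alkenes, the MOM ether and the C2 stereocentre, and both C4 epimers give the same ketone.

Step 11
Reactants: 20 (2S)-5-O-MOM flavanone from step 10
Product: 21 (2S)-2-{2-[(2E)-3,7-dimethylocta-2,6-dien-1-yl]-3,4-dimethoxyphenyl}-5-hydroxy-7-methoxy-6-(3-methylbut-2-en-1-yl)-2,3-dihydro-4H-chromen-4-one (CNP0112088.1)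
Conditions: HCl (1.25 M in MeOH), 0 °C → rt
Reagents that add atoms: none
Why: Acid-catalysed methanolysis of the MOM acetal, which is unusually labile peri to the C4 carbonyl. Acid is used instead of base to avoid retro-oxa-Michael opening to the chalcone, and the liberated phenol is tied up in a hydrogen bond to the ketone, which lowers its tendency to add to the neighbouring prenyl group.

## Compound list

1 | 5-methoxyresorcinol (5-methoxybenzene-1,3-diol) | COc1cc(O)cc(O)c1 | starting material
2 | 1-methoxy-3,5-bis(methoxymethoxy)benzene | COCOc1cc(OC)cc(OCOC)c1 | intermediate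
3 | [4-methoxy-2,6-bis(methoxymethoxy)phenyl]lithium | [Li]c1c(OCOC)cc(OC)cc1OCOC | intermediate (not isolated)
4 | 4-methoxy-2,6-bis(methoxymethoxy)benzaldehyde | O=Cc1c(OCOC)cc(OC)cc1OCOC | intermediate
5 | 2-hydroxy-4-methoxy-6-(methoxymethoxy)benzaldehyde | O=Cc1c(O)cc(OC)cc1OCOC | intermediate
6 | prenyl bromide (1-bromo-3-methylbut-2-ene) | CC(C)=CCBr | starting material
7 | 4-methoxy-2-(methoxymethoxy)-6-[(3-methylbut-2-en-1-yl)oxy]benzaldehyde | O=Cc1c(OCC=C(C)C)cc(OC)cc1OCOC | intermediate
8 | 4-methoxy-2-(methoxymethoxy)-5-(2-methylbut-3-en-2-yl)-6-oxocyclohexa-1,3-diene-1-carbaldehyde (ortho-dienone, racemic at C5) | O=CC1=C(OCOC)C=C(OC)C(C(C)(C)C=C)C1=O | intermediate (not isolated)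
9 | 6-hydroxy-4-methoxy-2-(methoxymethoxy)-3-(3-methylbut-2-en-1-yl)benzaldehyde | O=Cc1c(O)cc(OC)c(CC=C(C)C)c1OCOC | intermediate
10 | veratraldehyde (3,4-dimethoxybenzaldehyde) | COc1ccc(C=O)cc1OC | starting material
11 | geranyl bromide ((2E)-1-bromo-3,7-dimethylocta-2,6-diene) | CC(C)=CCC/C(C)=C/CBr | starting material
12 | lithium (3,4-dimethoxyphenyl){[2-(dimethylamino)ethyl](methyl)amino}methanolate | [Li+].[O-]C(N(C)CCN(C)C)c1ccc(OC)c(OC)c1 | intermediate (not isolated)
13 | lithium {[2-(dimethylamino)ethyl](methyl)amino}(2-lithio-3,4-dimethoxyphenyl)methanolate | [Li+].[Li]c1c(C([O-])N(C)CCN(C)C)ccc(OC)c1OC | intermediate (not isolated)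
14 | 2-[(2E)-3,7-dimethylocta-2,6-dien-1-yl]-3,4-dimethoxybenzaldehyde | O=Cc1ccc(OC)c(OC)c1C/C=C(\C)CCC=C(C)C | intermediate
15 | 1-ethenyl-2-[(2E)-3,7-dimethylocta-2,6-dien-1-yl]-3,4-dimethoxybenzene | C=Cc1ccc(OC)c(OC)c1C/C=C(\C)CCC=C(C)C | intermediate
16 | 2-(dimethoxymethyl)-5-methoxy-3-(methoxymethoxy)-4-(3-methylbut-2-en-1-yl)phenol | COC(OC)c1c(O)cc(OC)c(CC=C(C)C)c1OCOC | intermediate (not isolated)
17 | 3-methoxy-5-(methoxymethoxy)-6-(methoxymethylidene)-4-(3-methylbut-2-en-1-yl)cyclohexa-2,4-dien-1-one (ortho-quinone methide; its O-protonated form is the oxocarbenium ion) | COC=C1C(=O)C=C(OC)C(CC=C(C)C)=C1OCOC | intermediate (not isolated)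
18 | (2S,4S)-2-{2-[(2E)-3,7-dimethylocta-2,6-dien-1-yl]-3,4-dimethoxyphenyl}-4,7-dimethoxy-5-(methoxymethoxy)-6-(3-methylbut-2-en-1-yl)-3,4-dihydro-2H-chromene (2,4-cis) | COCOc1c(CC=C(C)C)c(OC)cc2c1[C@@H](OC)C[C@@H](c1ccc(OC)c(OC)c1C/C=C(\C)CCC=C(C)C)O2 | intermediate
19 | (2S)-2-{2-[(2E)-3,7-dimethylocta-2,6-dien-1-yl]-3,4-dimethoxyphenyl}-7-methoxy-5-(methoxymethoxy)-6-(3-methylbut-2-en-1-yl)-3,4-dihydro-2H-chromen-4-ol (C4 epimers) | COCOc1c(CC=C(C)C)c(OC)cc2c1C(O)C[C@@H](c1ccc(OC)c(OC)c1C/C=C(\C)CCC=C(C)C)O2 | intermediate
20 | (2S)-2-{2-[(2E)-3,7-dimethylocta-2,6-dien-1-yl]-3,4-dimethoxyphenyl}-7-methoxy-5-(methoxymethoxy)-6-(3-methylbut-2-en-1-yl)-2,3-dihydro-4H-chromen-4-one | COCOc1c(CC=C(C)C)c(OC)cc2c1C(=O)C[C@@H](c1ccc(OC)c(OC)c1C/C=C(\C)CCC=C(C)C)O2 | intermediate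
21 | (2S)-2-{2-[(2E)-3,7-dimethylocta-2,6-dien-1-yl]-3,4-dimethoxyphenyl}-5-hydroxy-7-methoxy-6-(3-methylbut-2-en-1-yl)-2,3-dihydro-4H-chromen-4-one | COc1cc2c(c(O)c1CC=C(C)C)C(=O)C[C@@H](c1ccc(OC)c(OC)c1C/C=C(\C)CCC=C(C)C)O2 | target

## Step count and least certain steps

Total: 11 steps. Longest linear sequence: 9 steps (steps 1–5, then 8–11). The styrene branch (steps 6–7) joins at step 8.

**Step 8 (key step, proposed new method).** Most likely failure is poor facial selectivity. The oxocarbenium ion is strongly delocalised over three ring oxygens, so its ion pair with the chiral anion may be loose, and the styrene offers no binding site. Two further risks are interception of the benzylic cation by the neighbouring geranyl alkene before the oxygen closes the ring, and erosion of the C2 configuration by reversible ionisation of C2–O1 if the mixture warms before the quench.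
Fallback (known chemistry only): starting from 9 and 15, the same three-component reaction is run with an achiral acid (diphenyl phosphate or catalytic TfOH, HC(OMe)3, CH2Cl2, low temperature) to give racemic 2,4-cis-4-methoxyflavan F1. Hydrolysis and oxidation as in steps 9 and 10 give racemic flavan-4-ol F2 and racemic 5-O-MOM flavanone F3. Kinetic resolution of F3 by asymmetric transfer hydrogenation (RuCl[(R,R)-TsDPEN](p-cymene) or its antipode, HCO2H/Et3N), with the catalyst antipode chosen so that the 2R ketone is reduced, converts the unwanted enantiomer into (2R,4R)-cis-flavan-4-ol F4 and leaves the 2S ketone. Chromatographic separation returns the route at 20, at the cost of at most half the material.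

**Step 5.** Most likely failure is diversion of the rearrangement: enolisation of the ortho-dienone before the Cope shift, which leaves a 1,1-dimethylallyl group on the carbon next to the phenol, or Lewis-acid ionisation of the prenyl ether with loss of the prenyl group.
Fallback: starting from 5, the phenol is silylated (TIPSOTf, 2,6-lutidine) to 4-methoxy-2-(methoxymethoxy)-6-[(triisopropylsilyl)oxy]benzaldehyde F5. The aldehyde is masked by condensation with N,N'-dimethylethylenediamine as imidazolidine F6. Directed lithiation (n-BuLi, THF, 0 °C) then occurs at the C–H between the MOM-oxy and methoxy groups, the bulky silyl ether shielding the other site. Transmetalation with CuBr·SMe2, alkylation with 6 and mild aqueous acid work-up give the prenylated silyl ether aldehyde F7. Bu4NF removes the silyl group and the route is rejoined at 9.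

**Step 6.** Most likely failure is low conversion in the alkylation: the surplus n-BuLi needed for the lithiation competes for the allylic bromide, and SN2' attack or halogen–metal exchange can divert the aryllithium.
Fallback: starting from 10, the same amino-alkoxide-directed lithiation is quenched with iodine to give 2-iodo-3,4-dimethoxybenzaldehyde F8. Wittig methylenation gives 1-ethenyl-2-iodo-3,4-dimethoxybenzene F9. Iodine–lithium exchange (t-BuLi, 2 equiv, −78 °C), transmetalation with CuBr·SMe2 and reaction with 11 then introduce the geranyl group from a stoichiometrically defined arylcopper species, rejoining the route at 15.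

**Step 9.** Most likely failure is elimination of methanol across C3–C4 to the flav-3-ene instead of capture of the cation by water, with partial loss of the MOM group if more acid is used to force conversion.
Fallback: starting from 18, the benzylic C4–H is oxidised directly with DDQ in CH2Cl2/pH 7 buffer at 0 °C. Hydride abstraction from the most electron-rich benzylic position gives the oxocarbenium ion, which water converts to the ketone, so 19 is bypassed and the route is rejoined at 20.

## Further compounds

F1 | step 8 | racemic 2,4-cis-2-{2-[(2E)-3,7-dimethylocta-2,6-dien-1-yl]-3,4-dimethoxyphenyl}-4,7-dimethoxy-5-(methoxymethoxy)-6-(3-methylbut-2-en-1-yl)-3,4-dihydro-2H-chromene | COCOc1c(CC=C(C)C)c(OC)cc2c1C(OC)CC(c1ccc(OC)c(OC)c1C/C=C(\C)CCC=C(C)C)O2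
F2 | step 8 | racemic 2-{2-[(2E)-3,7-dimethylocta-2,6-dien-1-yl]-3,4-dimethoxyphenyl}-7-methoxy-5-(methoxymethoxy)-6-(3-methylbut-2-en-1-yl)-3,4-dihydro-2H-chromen-4-ol (C4 epimers) | COCOc1c(CC=C(C)C)c(OC)cc2c1C(O)CC(c1ccc(OC)c(OC)c1C/C=C(\C)CCC=C(C)C)O2
F3 | step 8 | racemic 2-{2-[(2E)-3,7-dimethylocta-2,6-dien-1-yl]-3,4-dimethoxyphenyl}-7-methoxy-5-(methoxymethoxy)-6-(3-methylbut-2-en-1-yl)-2,3-dihydro-4H-chromen-4-one | COCOc1c(CC=C(C)C)c(OC)cc2c1C(=O)CC(c1ccc(OC)c(OC)c1C/C=C(\C)CCC=C(C)C)O2
F4 | step 8 | (2R,4R)-2-{2-[(2E)-3,7-dimethylocta-2,6-dien-1-yl]-3,4-dimethoxyphenyl}-7-methoxy-5-(methoxymethoxy)-6-(3-methylbut-2-en-1-yl)-3,4-dihydro-2H-chromen-4-ol | COCOc1c(CC=C(C)C)c(OC)cc2c1[C@H](O)C[C@H](c1ccc(OC)c(OC)c1C/C=C(\C)CCC=C(C)C)O2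
F5 | step 5 | 4-methoxy-2-(methoxymethoxy)-6-[(triisopropylsilyl)oxy]benzaldehyde | O=Cc1c(O[Si](C(C)C)(C(C)C)C(C)C)cc(OC)cc1OCOC
F6 | step 5 | 2-{4-methoxy-2-(methoxymethoxy)-6-[(triisopropylsilyl)oxy]phenyl}-1,3-dimethylimidazolidine | CN1CCN(C)C1c1c(O[Si](C(C)C)(C(C)C)C(C)C)cc(OC)cc1OCOC
F7 | step 5 | 4-methoxy-2-(methoxymethoxy)-3-(3-methylbut-2-en-1-yl)-6-[(triisopropylsilyl)oxy]benzaldehyde | O=Cc1c(O[Si](C(C)C)(C(C)C)C(C)C)cc(OC)c(CC=C(C)C)c1OCOC
F8 | step 6 | 2-iodo-3,4-dimethoxybenzaldehyde | O=Cc1ccc(OC)c(OC)c1I
F9 | step 6 | 1-ethenyl-2-iodo-3,4-dimethoxybenzene | C=Cc1ccc(OC)c(OC)c1I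
F0 | step 9 | none | none
A1 | alternative 1 | [(2S,3R)-3-{2-[(2E)-3,7-dimethylocta-2,6-dien-1-yl]-3,4-dimethoxyphenyl}oxiran-2-yl][6-fluoro-4-methoxy-2-(methoxymethoxy)-3-(3-methylbut-2-en-1-yl)phenyl]methanone | COCOc1c(CC=C(C)C)c(OC)cc(F)c1C(=O)[C@H]1O[C@@H]1c1ccc(OC)c(OC)c1C/C=C(\C)CCC=C(C)C
A2 | alternative 1 | (2E)-3-{2-[(2E)-3,7-dimethylocta-2,6-dien-1-yl]-3,4-dimethoxyphenyl}-1-[6-fluoro-4-methoxy-2-(methoxymethoxy)-3-(3-methylbut-2-en-1-yl)phenyl]prop-2-en-1-one | COCOc1c(CC=C(C)C)c(OC)cc(F)c1C(=O)/C=C/c1ccc(OC)c(OC)c1C/C=C(\C)CCC=C(C)C
A3 | alternative 2 | (2S)-2-{2-[(2E)-3,7-dimethylocta-2,6-dien-1-yl]-3,4-dimethoxyphenyl}-5,7-dihydroxy-6-(3-methylbut-2-en-1-yl)-2,3-dihydro-4H-chromen-4-one | Oc1cc2c(c(O)c1CC=C(C)C)C(=O)C[C@@H](c1ccc(OC)c(OC)c1C/C=C(\C)CCC=C(C)C)O2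
A4 | alternative 2 | methyl 4-[(2S)-2-{2-[(2E)-3,7-dimethylocta-2,6-dien-1-yl]-3,4-dimethoxyphenyl}-4-oxo-3,4-dihydro-2H-pyran-6-yl]-2-(3-methylbut-2-en-1-yl)-3-oxobutanoate (side-chain stereocentre undefined) | COC(=O)C(CC=C(C)C)C(=O)CC1=CC(=O)C[C@@H](c2ccc(OC)c(OC)c2C/C=C(\C)CCC=C(C)C)O1
A5 | alternative 3 | 2-{2-[(2E)-3,7-dimethylocta-2,6-dien-1-yl]-3,4-dimethoxyphenyl}-7-methoxy-5-(methoxymethoxy)-6-(3-methylbut-2-en-1-yl)-4H-chromen-4-one | COCOc1c(CC=C(C)C)c(OC)cc2oc(-c3ccc(OC)c(OC)c3C/C=C(\C)CCC=C(C)C)cc(=O)c12
A6 | alternative 3 | 2-iodo-5-methoxy-3-(methoxymethoxy)-4-(3-methylbut-2-en-1-yl)phenol | Oc1cc(OC)c(CC=C(C)C)c(OCOC)c1I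
A7 | alternative 3 | 1-ethynyl-2-[(2E)-3,7-dimethylocta-2,6-dien-1-yl]-3,4-dimethoxybenzene | C#Cc1ccc(OC)c(OC)c1C/C=C(\C)CCC=C(C)C
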